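All constants were drawn at random within sensible limits; the result is computed.

In a one-step first-order world a substrate falls to half its charge in a time given by one constant. This flask has two first-order steps on the same substrate, and the next run must either be charged more heavily or be left longer.

substrate 0.050 M; time 2.5 d

    substrate → target (k1 = 2.25 × 10⁻⁶ s⁻¹)
    substrate → side product (k2 = 9.18 × 10⁻⁷ s⁻¹)

- at 2.5 d, what has stopped the reaction, if anything has (it is still moving / all of the substrate has reacted / forward and back rates have come level)
- how much of the substrate has reacted by 2.5 d
- how much target there is at 2.5 d, in percent of the substrate charged
- how much side product there is at 2.5 d, in percent of the substrate charged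

- the reaction counts as stopped when no species that holds the substrate changes by six tenths of a point or more over the second half of the time
- run time (flask): 2.5 d

Both steps draw on one pool of substrate, so their constants add:

h = ln(2) / (2.25 × 10⁻⁶ s⁻¹ + 9.18 × 10⁻⁷ s⁻¹) = 2.53 d

This h is the shared half-life, the time in which both steps together halve the substrate. It is shorter than the half-life by either step by itself, which are 3.6 d and 8.7 d. The expression holds no concentration, so the charge is no lever on the fraction reacted, and the time is what the next run can change. Both rates carry the same substrate concentration, so target forms faster than side product by the selectivity factor 2.5, and target takes a constant share s of whatever reacts: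

s = 2.25 × 10⁻⁶ s⁻¹ / (2.25 × 10⁻⁶ s⁻¹ + 9.18 × 10⁻⁷ s⁻¹) = 71.0%

The reckoning made here for the flask at 2.5 d runs:

substrate left = 0.5^(t/h) = 50.4%

substrate reacted = 49.6%

target = s × reacted = 35.2%

side product = 14.4%

The substrate falls by 21 percentage points between 1.25 d and 2.50 d, so the flask counts as moving. The next run is therefore to be left longer at the same charge: waiting adds target, while the split stays at s.

The forecast says it is still moving, with 49.6% reacted, 35.2% target and 14.4% side product, on the grounds of “a half-life of roughly 2.5 d”.

In the flask, it is still moving, with 49.6% reacted, 35.2% target and 14.4% side product. Between 1.25 d and 2.50 d the shares in the flask moved by up to 21 points, and at 2.5 d 50% of the charge is still substrate. The same flask read at 6.0 d has stood 2.37 shared half-lives, which leaves 19.3% substrate and gives 57.3% target by the reckoning; its reading shows 19.4% substrate and 57.3% target.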